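(The numbers in the tables were computed for an exercise; scatter was added.)

A flask cannot capture with second nucleophile that has not yet gone in. So feeding second nucleophile helps target as far as capture happens before the feed ends, and the earlier runs can tell us how far that is.

| flask | substrate | first nucleophile | second nucleophile | remark | time |
|---|---|---|---|---|---|
| spring | 0.0020 M | 1.3 equiv | 2 equiv | run made earlier |  |
| midnight | 0.0028 M | 1.3 equiv | 2 equiv | run made earlier |  |
| dusk | 0.0044 M | 1.3 equiv | 2 equiv | run made earlier |  |
| autumn | 0.0020 M | 1.3 equiv | 3 equiv | run made earlier |  |
| violet | 0.0020 M | 1.30 equiv | 2.00 equiv (fed, over 5.0 s) | all else is in the flask from the start; the feed brings no volume worth counting | 4.0 min |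
| green | 0.0020 M | 1.30 equiv | 2.00 equiv (fed, over 50 s) | all else is in the flask from the start; the feed brings no volume worth counting | 4.0 min |
| amber | 0.0020 M | 1.30 equiv | 2.00 equiv | everything together at the start | 4.0 min |
| teal | 0.0020 M (fed, over 50 s) | 1.30 equiv | 2.00 equiv | all else is in the flask from the start; the feed brings no volume worth counting | 4.0 min |

- spring (time / min: target / %, other capture product / %): 0.200: 3.4, 4.1; 0.667: 5.6, 7.6; 1.00: 6.5, 9.3; 1.50: 7.4, 10.7; 2.50: 8.3, 12.4; 3.00: 8.1, 12.7; 4.00: 8.7, 13.2
- midnight (time / min: target / %, other capture product / %): 0.200: 2.9, 4.2; 0.667: 5.4, 7.9; 1.00: 6.1, 9.5; 1.50: 7.5, 10.1; 2.50: 7.2, 11.4; 3.00: 7.7, 11.9; 4.00: 8.2, 12.7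
- dusk (time / min: target / %, other capture product / %): 0.333: 4.1, 6.1; 0.500: 4.6, 6.5; 0.667: 5.1, 7.1; 1.00: 6.4, 7.7; 1.50: 6.2, 9.1; 2.50: 7.0, 9.8; 4.00: 7.6, 9.9
- autumn (time / min: target / %, other capture product / %): 0.833: 5.6, 11.5; 1.50: 6.6, 14.1; 2.50: 6.8, 16.2; 3.00: 7.4, 15.7; 4.00: 7.9, 16.3

(each reading ± 0.3 percentage points)



- the best flask by share of target in target plus other capture product; "all alike" if 1.5 percentage points covers them all (violet / green / amber / teal / all alike)
- share of target in target plus other capture product at the end, violet
- share of target in target plus other capture product at the end, green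
- share of target in target plus other capture product at the end, amber
- share of target in target plus other capture product at the end, teal

Spring ends at target 8.7% and other capture product 13.2%, so its odds, other capture per target, are 1.52. Amber repeats spring, which gives a share of 39.7%. Autumn's 3 equiv gives odds of 2.06, a rise by 1.36 where the charge rose by 1.50. That is roughly proportional, but the shortfall is a warning.

So we let the odds follow the second nucleophile present. A capture during a feed of second nucleophile meets the fraction fed so far, and averaging over captures equals averaging over the feed time the fraction of capture still to come. We take the timing of capture from spring. Of spring's 21.9%, the fraction left is 0.658 at 0.200 min, 0.397 at 0.667 min and 0.279 at 1.00 min. Straight chords, the last one cut off at the end of green's 50 s, average 0.568, and this is the exposure, the share of its charge that the average capture meets. Green's share is then 53.7%.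

But chords run above a curve bending this way, so our exposure is somewhat high. For violet's 5.0 s the exposure is 0.929, which gives 41.5%. Teal has full exposure, but spring's odds, as read, rise from 1.21 at 0.200 min to 1.52 at the end. Teal's substrate feed delays its capture, so our estimate puts teal's share slightly below amber's.

The forecast named green, with violet 42.5%, green 54%, amber 40% and teal 40%, on the ground that “withholding the second nucleophile early should favour target”.

The simulation gives violet 41.7%, green 55.3%, amber 39.3% and teal 37.1%, so green is best and the forecast stands.

    substrate ⇌ intermediate (K = 0.00970, k = 0.0210 s⁻¹)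
    first nucleophile + intermediate → target (k = 330 L mol⁻¹ s⁻¹)
    second nucleophile + intermediate → other capture product (k = 270 L mol⁻¹ s⁻¹)
    first nucleophile ⇌ dormant form (K = 0.670, k = 0.00790 s⁻¹)
    2 substrate → homo dimer (k = 26.0 L mol⁻¹ s⁻¹)

Green's odds over amber's come to 0.524, under our exposure of 0.568. The largest single effect on the gap between green and teal is the turning of substrate into homo dimer: without that step the gap falls from 18 percentage points to 6.6 points. In green, half of that step's turnover up to 4.0 min is done by 0.115 min, inside the feed.

For green's neighbour with 3.40 equiv of second nucleophile, the exposure gives 40.6%. The simulation gives 44.7%, higher, in the direction of autumn's shortfall.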